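**Plan**

1. Ring atoms of the target: C1 carbonyl, C2 propenyl carbon, C3, C4 quaternary methoxy carbon, C5 methoxy carbon, C6. The retrosynthesis cuts, in order: the O–CH3 bond at C4; the C2=C3 unsaturation; the C4–O bond, exchanged for a C6–S bond by a retro-[2,3] shift; the C6–S bond (back to C6–OH); the C4–C bond to the arylpropenyl chain; the C2–C bond to the propenyl chain.
2. Enabling feature: in the six-membered carbocycle, C4 is the far end of the allyl triad C6–C5=C4. Oxygen passed from a sulfoxide on C6 to C4 therefore makes the C4–O bond, the C4 stereocentre and the C1(=O)–C6=C5(OMe) vinylogous ester in one event.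
3. Forward: no ring is built. The carbocycle is the dearomatised ring of 2,3,4-trimethoxybenzaldehyde (as a quinone monoketal). The propenyl chain is joined at C2 by rhodium-catalysed conjugate addition, the arylpropenyl chain at C4 by alkenyllithium addition with carbonyl transposition. C6 then goes from ketone to alcohol to sulfide, the shift is run, and dehydrogenation and O-methylation finish.
4. Stereochemistry: C2 comes from (S)-BINAP/rhodium and is temporary (it makes every intermediate a single diastereomer and is erased by the dehydrogenation). The C6 (S) alcohol comes from CBS reduction and is inverted to (R) by thiolate. C4 (S) comes from C6 by suprafacial transfer. Both E alkenes come from the boronic acid and from syn-hydrozirconation.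

Key step: step 11

Assumption: the facial sense of the rhodium addition is taken from cyclohex-2-enone ((S)-BINAP giving 5S), and in the CBS reduction the ketal-bearing flank of the ketone is taken as the larger group; should either prove opposite, the enantiomeric ligand or catalyst is used.
Remark: C1–C6 in the Why lines are the target ring locants defined above; systematic names carry their own locants.

**Route**

Step 1
Reactants: 1 2,3,4-trimethoxybenzaldehyde
Product: 3 2,3,4-trimethoxyphenol, via aryl formate 2 (not isolated)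
Conditions: 30% H2O2, cat. H2SO4, MeOH, rt
Reagents that add atoms: hydrogen peroxide (OO)
Why: Acid-catalysed Dakin oxidation, in which the electron-rich aryl group migrates to oxygen in the perhydrate adduct and the formate 2 is methanolysed in the same flask.

Step 2
Reactants: 3 2,3,4-trimethoxyphenol
Product: 4 2,3,4,4-tetramethoxycyclohexa-2,5-dien-1-one
Conditions: PhI(OAc)2, MeOH, 0 °C to rt
Reagents that add atoms: methanol (CO)
Why: Hypervalent-iodine oxidative dearomatisation of a para-methoxyphenol, methanol being captured at the methoxy-bearing para carbon to give the quinone monoketal.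

Step 3
Reactants: 4 2,3,4,4-tetramethoxycyclohexa-2,5-dien-1-one; 5 (E)-prop-1-enylboronic acid
Product: 6 (5S)-2,3,4,4-tetramethoxy-5-[(E)-prop-1-enyl]cyclohex-2-en-1-one
Conditions: [Rh(OH)((S)-BINAP)]2 (1.5 mol%), dioxane–H2O 10:1, 35 °C
Reagents that add atoms: none
Why: Rhodium-catalysed asymmetric 1,4-addition of an alkenylboronic acid (Hayashi–Miyaura reaction) to the only unsubstituted enone alkene, the bisphosphine selecting the face so that the (5S) centre is expected and the E geometry of the boronic acid being retained.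

Step 4
Reactants: 7 4-ethynyl-1,2-dimethoxybenzene
Product: 9 1,2-dimethoxy-4-(prop-1-ynyl)benzene, via lithium acetylide 8 (not isolated)
Conditions: n-BuLi, THF, −78 °C; MeI, −78 °C to rt
Reagents that add atoms: iodomethane (CI)
Why: Deprotonation of the terminal alkyne followed by SN2 C-methylation of the acetylide.

Step 5
Reactants: 9 1,2-dimethoxy-4-(prop-1-ynyl)benzene
Product: 11 4-[(E)-2-iodoprop-1-enyl]-1,2-dimethoxybenzene, via alkenylzirconocene chloride 10 (not isolated)
Conditions: Cp2Zr(H)Cl (2 equiv), THF, 50 °C; then I2, 0 °C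
Reagents that add atoms: iodine (II)
Why: Syn-hydrozirconation under equilibrating conditions should place zirconium on the less hindered, methyl-bearing carbon, and iodinolysis of the C–Zr bond proceeds with retention to give the E iodide.

Step 6
Reactants: 11 4-[(E)-2-iodoprop-1-enyl]-1,2-dimethoxybenzene; 6 (5S)-2,3,4,4-tetramethoxy-5-[(E)-prop-1-enyl]cyclohex-2-en-1-one
Product: 14 (5S)-3-[(E)-1-(3,4-dimethoxyphenyl)prop-1-en-2-yl]-2,6,6-trimethoxy-5-[(E)-prop-1-enyl]cyclohex-2-en-1-one, via alkenyllithium 12 (not isolated), via tertiary carbinol 13 (not isolated)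
Conditions: t-BuLi (2 equiv per iodide), Et2O, −78 °C; then 6 in THF, −78 °C; then 1 M HCl, THF, 0 °C
Reagents that add atoms: water (O)
Why: Iodine–lithium exchange with retention of alkene geometry, 1,2-addition to the vinylogous ester carbonyl and acid-mediated Stork–Danheiser transposition join the fragments at C4, the ketal next to the new ketone being too deactivated to hydrolyse in dilute acid.

Step 7
Reactants: 14 (5S)-3-[(E)-1-(3,4-dimethoxyphenyl)prop-1-en-2-yl]-2,6,6-trimethoxy-5-[(E)-prop-1-enyl]cyclohex-2-en-1-one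
Product: 15 (1S,5S)-3-[(E)-1-(3,4-dimethoxyphenyl)prop-1-en-2-yl]-2,6,6-trimethoxy-5-[(E)-prop-1-enyl]cyclohex-2-en-1-ol
Conditions: (R)-2-methyl-CBS-oxazaborolidine [(R)-1-methyl-3,3-diphenyltetrahydro-1H,3H-pyrrolo[1,2-c][1,3,2]oxazaborole] (0.5 equiv), catecholborane, toluene, −78 to −40 °C
Reagents that add atoms: none
Why: Corey–Bakshi–Shibata reduction, in which the oxazaborolidine–borane complex binds the ketone away from its larger flank and delivers hydride to one face, so the C6 carbinol centre (S) is set by reagent control while low-temperature catecholborane spares the alkenes.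

Step 8
Reactants: 15 (1S,5S)-3-[(E)-1-(3,4-dimethoxyphenyl)prop-1-en-2-yl]-2,6,6-trimethoxy-5-[(E)-prop-1-enyl]cyclohex-2-en-1-ol
Product: 16 (2S,6S)-4-[(E)-1-(3,4-dimethoxyphenyl)prop-1-en-2-yl]-2-hydroxy-3-methoxy-6-[(E)-prop-1-enyl]cyclohex-3-en-1-one
Conditions: TsOH·H2O (5 mol%), acetone–H2O 20:1, 0 °C; NaHCO3 quench at full conversion
Reagents that add atoms: water (O)
Why: Specific-acid-catalysed hydrolysis of the dimethyl ketal, which with a dilute strong acid at low temperature is expected to outrun the rate-limiting C-protonation of the tetrasubstituted, conjugated enol ether.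

Step 9
Reactants: 16 (2S,6S)-4-[(E)-1-(3,4-dimethoxyphenyl)prop-1-en-2-yl]-2-hydroxy-3-methoxy-6-[(E)-prop-1-enyl]cyclohex-3-en-1-one
Product: 17 (1S,5S)-3-[(E)-1-(3,4-dimethoxyphenyl)prop-1-en-2-yl]-2-methoxy-6-oxo-5-[(E)-prop-1-enyl]cyclohex-2-en-1-yl methanesulfonate
Conditions: MsCl, Et3N, CH2Cl2, −40 °C
Reagents that add atoms: methanesulfonyl chloride (CS(=O)(=O)Cl)
Why: O-Sulfonylation of the secondary alcohol through the sulfene, which leaves the C–O bond and hence the (S) configuration at C6 untouched.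

Step 10
Reactants: 17 (1S,5S)-3-[(E)-1-(3,4-dimethoxyphenyl)prop-1-en-2-yl]-2-methoxy-6-oxo-5-[(E)-prop-1-enyl]cyclohex-2-en-1-yl methanesulfonate
Product: 18 (2R,6S)-4-[(E)-1-(3,4-dimethoxyphenyl)prop-1-en-2-yl]-3-methoxy-2-(phenylsulfanyl)-6-[(E)-prop-1-enyl]cyclohex-3-en-1-one
Conditions: PhSNa (1.05 equiv), THF–DMF, −40 °C
Reagents that add atoms: sodium benzenethiolate ([Na+].[S-]c1ccccc1)
Why: SN2 displacement at a carbon activated by the adjacent carbonyl inverts C6 to (R), the soft and weakly basic thiolate at low temperature limiting enolisation and SN2' attack being blocked at the fully substituted C4.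

Step 11
Reactants: 18 (2R,6S)-4-[(E)-1-(3,4-dimethoxyphenyl)prop-1-en-2-yl]-3-methoxy-2-(phenylsulfanyl)-6-[(E)-prop-1-enyl]cyclohex-3-en-1-one
Product: 21 (4S,6S)-4-[(E)-1-(3,4-dimethoxyphenyl)prop-1-en-2-yl]-4-hydroxy-3-methoxy-6-[(E)-prop-1-enyl]cyclohex-2-en-1-one, via allylic sulfoxide 19 (not isolated), via sulfenate ester 20 (not isolated)
Conditions: m-CPBA (1.0 equiv), NaHCO3, CH2Cl2, −78 °C; then P(OMe)3, MeOH, −78 °C to rt
Reagents that add atoms: m-CPBA (O=C(OO)c1cccc(Cl)c1)
Why: Oxidation at sulfur, the most nucleophilic site at −78 °C, gives allylic sulfoxide 19, which on warming undergoes the Mislow–Evans [2,3]-sigmatropic shift: the sulfinyl oxygen bonds to C4 while C6–S breaks and the ring alkene moves from C4=C5 to C5=C6, and sulfenate 20 is then cleaved at sulfur by the thiophile P(OMe)3. The closest known reaction type is the γ-hydroxylation of enones through α-sulfinyl β,γ-unsaturated ketones. No ring is closed; the five-atom array C4–C5–C6–S–O exists only in the envelope transition state. The new C4 stereocentre is controlled by the C6 stereocentre, because the shift is suprafacial and puts oxygen on the face of C4 that carried the C6–S bond, so (6R) becomes (4S). The step needs faithful 1,3-transfer and a favourable sulfoxide–sulfenate balance: the sulfur-bearing carbon belongs to one allyl system only and is flanked by a carbonyl carbon and a fully substituted alkene carbon, so sulfoxide syn-elimination has no hydrogen to remove; the new C5=C6 bond gains conjugation with the C1 ketone; and the thiophile drains the sulfenate irreversibly.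

Step 12
Reactants: 21 (4S,6S)-4-[(E)-1-(3,4-dimethoxyphenyl)prop-1-en-2-yl]-4-hydroxy-3-methoxy-6-[(E)-prop-1-enyl]cyclohex-2-en-1-one
Product: 23 (5S)-5-[(E)-1-(3,4-dimethoxyphenyl)prop-1-en-2-yl]-4-methoxy-1-[(E)-prop-1-enyl]-2,5-bis(trimethylsilyloxy)cyclohexa-1,3-diene, via dilithium alkoxide dienolate 22 (not isolated)
Conditions: LiN(iPr)2 (2.3 equiv), THF, −78 °C; Me3SiCl, −78 to 0 °C
Reagents that add atoms: chlorotrimethylsilane (C[Si](C)(C)Cl)
Why: After alkoxide formation, kinetic deprotonation of the vinylogous ester at its only sp3 alpha carbon (C2, also allylic) gives the cross-conjugated dienolate, and O-silylation traps both oxygens (silyl enol ether formation).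

Step 13
Reactants: 23 (5S)-5-[(E)-1-(3,4-dimethoxyphenyl)prop-1-en-2-yl]-4-methoxy-1-[(E)-prop-1-enyl]-2,5-bis(trimethylsilyloxy)cyclohexa-1,3-diene
Product: 25 (4S)-4-[(E)-1-(3,4-dimethoxyphenyl)prop-1-en-2-yl]-4-hydroxy-5-methoxy-2-[(E)-prop-1-enyl]cyclohexa-2,5-dien-1-one, via silyl ether dienone 24 (not isolated)
Conditions: Pd(OAc)2 (1.1 equiv), MeCN, rt; then K2CO3 (cat.), MeOH, 0 °C
Reagents that add atoms: none
Why: Saegusa–Ito oxidation, in which divalent palladium turns the silyl enol ether into a palladium enolate that loses the C3 hydride to install C2=C3 and erase the temporary C2 centre (a route that avoids a chalcogen oxide at the allylic C2 position, which would itself undergo a [2,3] shift), after which brief methanolysis removes the tertiary silyl ether.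

Step 14
Reactants: 25 (4S)-4-[(E)-1-(3,4-dimethoxyphenyl)prop-1-en-2-yl]-4-hydroxy-5-methoxy-2-[(E)-prop-1-enyl]cyclohexa-2,5-dien-1-one
Product: 27 (4S)-4-[(E)-1-(3,4-dimethoxyphenyl)prop-1-en-2-yl]-4,5-dimethoxy-2-[(E)-prop-1-enyl]cyclohexa-2,5-dien-1-one, via sodium alkoxide 26 (not isolated)
Conditions: NaH, THF–DMF, 0 °C; MeI, 0 °C to rt
Reagents that add atoms: iodomethane (CI)
Why: Williamson O-methylation of the tertiary alkoxide, in which no carbon acid competes and C4 keeps its configuration because only the O–H bond is broken.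

**Compound list**

1 | 2,3,4-trimethoxybenzaldehyde | COc1ccc(C=O)c(OC)c1OC | starting material
2 | 2,3,4-trimethoxyphenyl formate | COc1ccc(OC=O)c(OC)c1OC | intermediate
3 | 2,3,4-trimethoxyphenol | COc1ccc(O)c(OC)c1OC | intermediate
4 | 2,3,4,4-tetramethoxycyclohexa-2,5-dien-1-one | COC1=C(OC)C(OC)(OC)C=CC1=O | intermediate
5 | (E)-prop-1-enylboronic acid | C/C=C/B(O)O | starting material
6 | (5S)-2,3,4,4-tetramethoxy-5-[(E)-prop-1-enyl]cyclohex-2-en-1-one | C/C=C/[C@@H]1CC(=O)C(OC)=C(OC)C1(OC)OC | intermediate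
7 | 4-ethynyl-1,2-dimethoxybenzene | C#Cc1ccc(OC)c(OC)c1 | starting material
8 | lithium (3,4-dimethoxyphenyl)acetylide | [Li]C#Cc1ccc(OC)c(OC)c1 | intermediate
9 | 1,2-dimethoxy-4-(prop-1-ynyl)benzene | CC#Cc1ccc(OC)c(OC)c1 | intermediate
10 | chloro[(E)-1-(3,4-dimethoxyphenyl)prop-1-en-2-yl]bis(cyclopentadienyl)zirconium | C/C(=C\c1ccc(OC)c(OC)c1)[Zr](Cl)(C1C=CC=C1)C1C=CC=C1 | intermediate
11 | 4-[(E)-2-iodoprop-1-enyl]-1,2-dimethoxybenzene | I/C(C)=C/c1ccc(OC)c(OC)c1 | intermediate
12 | [(Z)-1-(3,4-dimethoxyphenyl)prop-1-en-2-yl]lithium | [Li]/C(C)=C/c1ccc(OC)c(OC)c1 | intermediate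
13 | (5S)-1-[(E)-1-(3,4-dimethoxyphenyl)prop-1-en-2-yl]-2,3,4,4-tetramethoxy-5-[(E)-prop-1-enyl]cyclohex-2-en-1-ol (both C1 epimers) | C/C=C/[C@@H]1CC(O)(/C(C)=C/c2ccc(OC)c(OC)c2)C(OC)=C(OC)C1(OC)OC | intermediate
14 | (5S)-3-[(E)-1-(3,4-dimethoxyphenyl)prop-1-en-2-yl]-2,6,6-trimethoxy-5-[(E)-prop-1-enyl]cyclohex-2-en-1-one | C/C=C/[C@@H]1CC(/C(C)=C/c2ccc(OC)c(OC)c2)=C(OC)C(=O)C1(OC)OC | intermediate
15 | (1S,5S)-3-[(E)-1-(3,4-dimethoxyphenyl)prop-1-en-2-yl]-2,6,6-trimethoxy-5-[(E)-prop-1-enyl]cyclohex-2-en-1-ol | C/C=C/[C@@H]1CC(/C(C)=C/c2ccc(OC)c(OC)c2)=C(OC)[C@H](O)C1(OC)OC | intermediate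
16 | (2S,6S)-4-[(E)-1-(3,4-dimethoxyphenyl)prop-1-en-2-yl]-2-hydroxy-3-methoxy-6-[(E)-prop-1-enyl]cyclohex-3-en-1-one | C/C=C/[C@@H]1CC(/C(C)=C/c2ccc(OC)c(OC)c2)=C(OC)[C@H](O)C1=O | intermediate
17 | (1S,5S)-3-[(E)-1-(3,4-dimethoxyphenyl)prop-1-en-2-yl]-2-methoxy-6-oxo-5-[(E)-prop-1-enyl]cyclohex-2-en-1-yl methanesulfonate | C/C=C/[C@@H]1CC(/C(C)=C/c2ccc(OC)c(OC)c2)=C(OC)[C@H](OS(C)(=O)=O)C1=O | intermediate
18 | (2R,6S)-4-[(E)-1-(3,4-dimethoxyphenyl)prop-1-en-2-yl]-3-methoxy-2-(phenylsulfanyl)-6-[(E)-prop-1-enyl]cyclohex-3-en-1-one | C/C=C/[C@@H]1CC(/C(C)=C/c2ccc(OC)c(OC)c2)=C(OC)[C@@H](Sc2ccccc2)C1=O | intermediate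
19 | (2R,6S)-4-[(E)-1-(3,4-dimethoxyphenyl)prop-1-en-2-yl]-3-methoxy-2-(phenylsulfinyl)-6-[(E)-prop-1-enyl]cyclohex-3-en-1-one (both sulfur epimers) | C/C=C/[C@@H]1CC(/C(C)=C/c2ccc(OC)c(OC)c2)=C(OC)[C@@H](S(=O)c2ccccc2)C1=O | intermediate
20 | (4S,6S)-4-[(E)-1-(3,4-dimethoxyphenyl)prop-1-en-2-yl]-3-methoxy-4-[(phenylsulfanyl)oxy]-6-[(E)-prop-1-enyl]cyclohex-2-en-1-one | C/C=C/[C@@H]1C[C@](OSc2ccccc2)(/C(C)=C/c2ccc(OC)c(OC)c2)C(OC)=CC1=O | intermediate
21 | (4S,6S)-4-[(E)-1-(3,4-dimethoxyphenyl)prop-1-en-2-yl]-4-hydroxy-3-methoxy-6-[(E)-prop-1-enyl]cyclohex-2-en-1-one | C/C=C/[C@@H]1C[C@](O)(/C(C)=C/c2ccc(OC)c(OC)c2)C(OC)=CC1=O | intermediate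
22 | dilithium salt of 21 (C4 alkoxide and C1–C2 dienolate) | C/C=C/C1=C(O[Li])C=C(OC)[C@@](O[Li])(/C(C)=C/c2ccc(OC)c(OC)c2)C1 | intermediate
23 | (5S)-5-[(E)-1-(3,4-dimethoxyphenyl)prop-1-en-2-yl]-4-methoxy-1-[(E)-prop-1-enyl]-2,5-bis(trimethylsilyloxy)cyclohexa-1,3-diene | C/C=C/C1=C(O[Si](C)(C)C)C=C(OC)[C@@](O[Si](C)(C)C)(/C(C)=C/c2ccc(OC)c(OC)c2)C1 | intermediate
24 | (4S)-4-[(E)-1-(3,4-dimethoxyphenyl)prop-1-en-2-yl]-5-methoxy-2-[(E)-prop-1-enyl]-4-(trimethylsilyloxy)cyclohexa-2,5-dien-1-one | C/C=C/C1=C[C@](O[Si](C)(C)C)(/C(C)=C/c2ccc(OC)c(OC)c2)C(OC)=CC1=O | intermediate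
25 | (4S)-4-[(E)-1-(3,4-dimethoxyphenyl)prop-1-en-2-yl]-4-hydroxy-5-methoxy-2-[(E)-prop-1-enyl]cyclohexa-2,5-dien-1-one | C/C=C/C1=C[C@](O)(/C(C)=C/c2ccc(OC)c(OC)c2)C(OC)=CC1=O | intermediate
26 | sodium alkoxide of 25 | C/C=C/C1=C[C@](O[Na])(/C(C)=C/c2ccc(OC)c(OC)c2)C(OC)=CC1=O | intermediate
27 | (4S)-4-[(E)-1-(3,4-dimethoxyphenyl)prop-1-en-2-yl]-4,5-dimethoxy-2-[(E)-prop-1-enyl]cyclohexa-2,5-dien-1-one (CNP0258625.1) | C/C=C/C1=C[C@](OC)(/C(C)=C/c2ccc(OC)c(OC)c2)C(OC)=CC1=O | target

**Step count and risks**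

Total step count: 14. Longest linear sequence: 12 steps (from 1 through steps 1–3 and 6–14); the alkenyl iodide branch (steps 4–5) joins at step 6.

Steps most likely to fail:

Step 8. The acid may protonate the dienol ether or ionise the allylic alcohol (leading on to dehydrative aromatisation), or the product ketol may shift through its enediol, before ketal cleavage is complete. The fallback postpones the unmasking until after the sigmatropic shift, when the ketal has become a vinylogous ortho ester that hydrolyses under far milder acid than anything else in the molecule. It sets out from 15: redox condensation with PhSSPh and PBu3 in THF (Hata reaction, inversion at C6) should give the (6R)-phenylthio ketal F1. Oxidation with m-CPBA at −78 °C gives the sulfoxide F2, which rearranges on warming to the sulfenate F3 by the same suprafacial course ((6R) to (4S)). P(OMe)3 in MeOH then releases the tertiary alcohol F4. Brief exposure of F4 to oxalic acid on wet silica gel, with water expected to enter at the less hindered ketal carbon C1, returns to the route at 21.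

Step 10. The thiolate may act as a base, so that enolisation of the mesylate or of the α-thio ketone epimerises C6 or moves the C4=C5 bond into conjugation with the ketone. The fallback avoids both the sulfonate and free thiolate. It sets out from 16, which is treated directly with PhSSPh and PBu3 in THF at rt; the alkoxyphosphonium ion is displaced with inversion under essentially neutral conditions, and the route is rejoined at 18 with no new compound.

Step 7. Facial selectivity may be poor if the catalyst does not distinguish the ketal flank from the alkene flank, or if the substrate bias from C2 opposes it. The fallback gives up reagent control. It sets out from 14: Luche reduction (NaBH4, CeCl3·7H2O, MeOH, −78 °C) should give 15 together with its C6 epimer, the (1R,5S)-alcohol F5. The two are diastereomers because of the C2 centre and are separated by chromatography. F5 is oxidised back to 14 with Dess–Martin periodinane and recycled, and the route is rejoined at 15.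

**Further compounds**

F1 | step 8 | {(1R,5S)-3-[(E)-1-(3,4-dimethoxyphenyl)prop-1-en-2-yl]-2,6,6-trimethoxy-5-[(E)-prop-1-enyl]cyclohex-2-en-1-yl}(phenyl)sulfane | C/C=C/[C@@H]1CC(/C(C)=C/c2ccc(OC)c(OC)c2)=C(OC)[C@@H](Sc2ccccc2)C1(OC)OC
F2 | step 8 | S-oxide of F1 (both sulfur epimers) | C/C=C/[C@@H]1CC(/C(C)=C/c2ccc(OC)c(OC)c2)=C(OC)[C@@H](S(=O)c2ccccc2)C1(OC)OC
F3 | step 8 | (1S,5S)-1-[(E)-1-(3,4-dimethoxyphenyl)prop-1-en-2-yl]-2,4,4-trimethoxy-5-[(E)-prop-1-enyl]cyclohex-2-en-1-yl benzenesulfenate | C/C=C/[C@@H]1C[C@](OSc2ccccc2)(/C(C)=C/c2ccc(OC)c(OC)c2)C(OC)=CC1(OC)OC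
F4 | step 8 | (1S,5S)-1-[(E)-1-(3,4-dimethoxyphenyl)prop-1-en-2-yl]-2,4,4-trimethoxy-5-[(E)-prop-1-enyl]cyclohex-2-en-1-ol | C/C=C/[C@@H]1C[C@](O)(/C(C)=C/c2ccc(OC)c(OC)c2)C(OC)=CC1(OC)OC
F0 | step 10 | none | none
F5 | step 7 | (1R,5S)-3-[(E)-1-(3,4-dimethoxyphenyl)prop-1-en-2-yl]-2,6,6-trimethoxy-5-[(E)-prop-1-enyl]cyclohex-2-en-1-ol | C/C=C/[C@@H]1CC(/C(C)=C/c2ccc(OC)c(OC)c2)=C(OC)[C@@H](O)C1(OC)OC
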